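**Plan**

1. Numbering: bicyclo[3.3.1]nonane with bridgeheads C1 (prenyl) and C5 (lavandulyl); C2–C3–C4 is the triketone arc (ring A = C1, C2, C3, C4, C5, C9), C6–C7–C8 the second arc (ring B), C9 the bridge ketone, C10 the first carbon of the C7 prenyl.
2. Enabling feature: the C7 prenyl is endo, so C10 lies under C3. As an aldehyde carbon it can be bonded to C3 to give an adamantane that only the endo epimer can close. Before C1 and C3 are substituted, the two enol carbons of ring A are constitutionally equivalent.
3. Retrosynthesis: cut C3–aroyl and C1–prenyl (lithiations of a vinylogous methyl ester); cut C10–C11 (vinyl addition and cross-metathesis from a C7-endo aldehyde); reconnect C3–C10 as a temporary aldol bond; then cut C3–C10 and C1–C8 (Michael) to a 2,2-disubstituted cyclohexane-1,3,5-trione, itself cut at two Claisen bonds to a dialkylated acetoacetate.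
4. Forward: ring A is made first from acyclic material; ring B and the cage ring close in one Michael–aldol cascade; the cage is reopened by retro-aldol with in situ vinylation; C7, C1 and C3 are completed last.
5. Stereochemistry: the side-chain centre comes from (R)-lavandulol; C1 and C5 from a chiral ammonium ion pair that selects one of the two enol carbons; the endo configuration at C7 is enforced and stored by the cage.

Key step: step 10

Abbreviation: Lav = (2S)-5-methyl-2-(prop-1-en-2-yl)hex-4-en-1-yl, the lavandulyl group with the unchanged stereocentre of (R)-lavandulol (the descriptor changes only through CIP ranking).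
Assumption: the sense of induction in step 10 cannot be predicted and has to be read from a first run; the ammonium salt is then used as the pseudoenantiomer that delivers the drawn cage.
Assumption: O-methylation in step 12 gives both vinylogous ester regioisomers; the 4-methoxy isomer is carried on, and the 2-methoxy isomer is hydrolysed back (1 M HCl, THF) and methylated again.

**Route**

Step 1
Reactants: 1 diethyl 2-(propan-2-ylidene)propanedioate
Product: 2 2-(propan-2-ylidene)propane-1,3-diol
Conditions: i-Bu2AlH (4.4 equiv), CH2Cl2, −78 → 0 °C; aq. potassium sodium tartrate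
Reagents that add atoms: none
Why: Ester-to-alcohol reduction with the Lewis acidic aluminium hydride proceeds by 1,2-addition at both esters, because hydride delivery to the fully substituted β-carbon is disfavoured.

Step 2
Reactants: 2 2-(propan-2-ylidene)propane-1,3-diol
Product: 3 2-(hydroxymethyl)-3-methylbut-2-enal
Conditions: activated MnO2 (10 equiv), CH2Cl2, rt
Reagents that add atoms: none
Why: MnO2 oxidation of an allylic alcohol should stop after one of the two equivalent CH2OH groups, since the remaining alcohol then sits on an electron-poor enal alkene and is oxidised far more slowly.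

Step 3
Reactants: 3 2-(hydroxymethyl)-3-methylbut-2-enal
Product: 4 2-(dimethoxymethyl)-3-methylbut-2-en-1-ol
Conditions: HC(OMe)3, MeOH, pyridinium p-toluenesulfonate (cat.), rt; Et3N quench
Reagents that add atoms: trimethyl orthoformate, COC(OC)OC
Why: Acid-catalysed acetalisation with the orthoformate as water scavenger masks the aldehyde for the enolate chemistry of steps 7–9, and the fully substituted β-carbon prevents conjugate addition of methanol.

Step 4
Reactants: 4 2-(dimethoxymethyl)-3-methylbut-2-en-1-ol
Product: 5 1-bromo-2-(dimethoxymethyl)-3-methylbut-2-ene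
Conditions: CBr4, PPh3, 2,6-lutidine, CH2Cl2, −20 → 0 °C; filtered through Et3N-deactivated silica and used at once
Reagents that add atoms: carbon tetrabromide, BrC(Br)(Br)Br
Why: Appel bromination converts the primary allylic alcohol into the bromide under buffered, non-acidic conditions that leave the acetal intact.

Step 5
Reactants: 6 (R)-lavandulol
Product: 7 (R)-lavandulyl iodide
Conditions: I2, PPh3, imidazole, CH2Cl2, 0 °C → rt
Reagents that add atoms: iodine, [I][I]
Why: Appel-type iodination substitutes the primary alcohol by SN2 at CH2 and does not touch the neighbouring stereocentre, which is carried unchanged into the target.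

Step 6
Reactants: 8 methyl acetoacetate; 7 (R)-lavandulyl iodide
Product: 9 methyl 2-Lav-3-oxobutanoate (epimers at C2)
Conditions: 8 (2.5 equiv), NaH, THF–DMF, 0 °C; then 7, 55 °C
Reagents that add atoms: none
Why: Acetoacetic ester alkylation: the soft sodium enolate should displace the β-branched primary iodide by SN2 in preference to E2, and the excess of 8 suppresses dialkylation.

Step 7
Reactants: 9 methyl 2-Lav-3-oxobutanoate; 5 1-bromo-2-(dimethoxymethyl)-3-methylbut-2-ene
Product: 10 methyl 2-[2-(dimethoxymethyl)-3-methylbut-2-en-1-yl]-2-Lav-3-oxobutanoate (both epimers at C2)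
Conditions: NaH, THF, 0 °C; then 5, 0 °C → rt
Reagents that add atoms: none
Why: A second acetoacetate C-alkylation, now with a reactive allylic bromide, builds the quaternary carbon that becomes C5; both epimers are used because this carbon is no longer stereogenic once the symmetric trione ring is closed.

Step 8
Reactants: 10 methyl 2-[2-(dimethoxymethyl)-3-methylbut-2-en-1-yl]-2-Lav-3-oxobutanoate
Product: 11 methyl 2-[2-(dimethoxymethyl)-3-methylbut-2-en-1-yl]-2-Lav-3,5-dioxohexanoate (mainly enol)
Conditions: LiN(SiMe3)2 (2.2 equiv), THF, −78 °C; 1-acetyl-1H-benzotriazole (1.1 equiv), −78 → 0 °C; aq. NH4Cl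
Reagents that add atoms: 1-acetyl-1H-benzotriazole, CC(=O)n1nnc2ccccc12
Why: Crossed Claisen condensation: the methyl group is the only enolisable position of the ketone, its lithium enolate is C-acylated by the N-acylbenzotriazole, and the second equivalent of base takes up the acidic 1,3-diketone as it forms.

Step 9
Reactants: 11 methyl 2-[2-(dimethoxymethyl)-3-methylbut-2-en-1-yl]-2-Lav-3,5-dioxohexanoate
Product: 13 2-(2-formyl-3-methylbut-2-en-1-yl)-2-Lav-cyclohexane-1,3,5-trione, via acetal trione 12 (not isolated)
Conditions: LiN(i-Pr)2 (3.2 equiv), THF–DMPU, −78 → 25 °C; then 1 M HCl, THF, 0 °C; kept cold and used at once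
Reagents that add atoms: water, O
Why: Dieckmann (intramolecular Claisen) condensation of the 1,3-diketone dianion, whose terminal carbanion attacks the methyl ester in a 6-exo-trig closure helped by the gem-dialkyl effect, gives the trione as its stable enolate, and the acidic work-up then hydrolyses the labile α,β-unsaturated dimethyl acetal.

Step 10
Reactants: 13 2-(2-formyl-3-methylbut-2-en-1-yl)-2-Lav-cyclohexane-1,3,5-trione
Product: 14 cage ketol, 10-hydroxy-8,8-dimethyl-5-Lav-adamantane-2,4,9-trione (plan numbering)
Conditions: O-allyl-N-(9-anthracenylmethyl)cinchonidinium or -cinchoninium bromide (20 mol %, the pseudoenantiomer that furnishes 14), CsOH·H2O (30 mol %), toluene–CHCl3 7:3, 4 Å molecular sieves, −40 °C; aq. NH4Cl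
Reagents that add atoms: none
Why: Proposed new method: within the chiral ammonium ion pair one of the two enol carbons of ring A (C1) adds to the β,β-dimethyl enal carbon C8 in a 6-endo-trig Michael addition that closes ring B, the aldehyde enolate is protonated at C7, and the remaining enol carbon C3 then adds to the aldehyde carbon C10 in a 6-(enolendo)-exo-trig aldol that closes the adamantane. The closest known reaction type is the base- or phase-transfer-mediated Michael–aldol annulation of dearomatised acylphloroglucinols carrying the same 2-formyl-3-methylbut-2-enyl chain, including its enantioselective ammonium-salt variant; new here is that the catalyst must choose between two diastereotopic enol termini of a preformed, non-acylated trione. C5 and C1 are set by which terminus attacks (catalyst control), and because of the lavandulyl centre the wrong sense gives a separable diastereomer, not an enantiomer. C7 is set by the cage, since only the endo aldehyde can be reached by C3 and the exo epimer returns through the aldehyde enol; C3 is dictated by the cage geometry, and the C10 hydroxyl is expected on the face away from the axial C8 methyl (this centre is erased in step 11). The step needs C- over O-attack and group selectivity only: ring A is symmetric, so there is no regiochemical choice, and the quaternary C5 blocks aromatisation.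

Step 11
Reactants: 14 cage ketol
Product: 16 7-endo-(1-hydroxyprop-2-en-1-yl)-8,8-dimethyl-5-Lav-bicyclo[3.3.1]nonane-2,4,9-trione (both carbinol epimers), via endo aldehyde lithium enolate 15 (not isolated)
Conditions: LiN(SiMe3)2 (1.0 equiv), THF, −78 → −30 °C; then CeCl3 (2 equiv), CH2=CHMgBr (2 equiv), −78 °C; aq. NH4Cl
Reagents that add atoms: vinylmagnesium bromide, C=C[Mg]Br
Why: Deprotonation of the carbinol triggers retro-aldol cleavage of C3–C10, driven by formation of the 2,4-diketone enolate (which also shields C2 and C4), and the released endo aldehyde is trapped at once by 1,2-addition of the non-basic vinylcerium reagent before C7 can epimerise.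

Step 12
Reactants: 16 7-endo-(1-hydroxyprop-2-en-1-yl)-8,8-dimethyl-5-Lav-bicyclo[3.3.1]nonane-2,4,9-trione
Product: 17 7-endo-(1-hydroxyprop-2-en-1-yl)-4-methoxy-8,8-dimethyl-5-Lav-bicyclo[3.3.1]non-3-ene-2,9-dione
Conditions: Me2SO4, K2CO3, acetone, rt; chromatographic separation from the 2-methoxy isomer
Reagents that add atoms: dimethyl sulfate, COS(=O)(=O)OC
Why: O-Methylation of the cyclic 1,3-diketone enolate with a hard electrophile gives the vinylogous methyl ester that protects ring A, and the isomer with the enone carbonyl at C2, next to C1–H, is the one that allows the later bridgehead lithiation.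

Step 13
Reactants: 17 7-endo-(1-hydroxyprop-2-en-1-yl)-4-methoxy-8,8-dimethyl-5-Lav-bicyclo[3.3.1]non-3-ene-2,9-dione
Product: 18 7-endo-(1-acetoxyprop-2-en-1-yl)-4-methoxy-8,8-dimethyl-5-Lav-bicyclo[3.3.1]non-3-ene-2,9-dione
Conditions: Ac2O, pyridine, DMAP (cat.), CH2Cl2, rt
Reagents that add atoms: acetic anhydride, CC(=O)OC(C)=O
Why: DMAP-catalysed acylation of the secondary allylic alcohol provides the leaving group for π-allyl formation.

Step 14
Reactants: 18 7-endo-(1-acetoxyprop-2-en-1-yl)-4-methoxy-8,8-dimethyl-5-Lav-bicyclo[3.3.1]non-3-ene-2,9-dione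
Product: 19 7-endo-allyl-4-methoxy-8,8-dimethyl-5-Lav-bicyclo[3.3.1]non-3-ene-2,9-dione
Conditions: Pd2(dba)3 (cat.), n-Bu3P, HCO2H, Et3N, THF, 40 °C
Reagents that add atoms: none
Why: Tsuji-type formate reduction: zerovalent palladium ionises the allylic acetate and hydride from the formate ligand is delivered to the more substituted allyl terminus under n-Bu3P control, giving the terminal alkene with C10 as CH2 and leaving C7 untouched.

Step 15
Reactants: 19 7-endo-allyl-4-methoxy-8,8-dimethyl-5-Lav-bicyclo[3.3.1]non-3-ene-2,9-dione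
Product: 20 4-methoxy-8,8-dimethyl-7-endo-(3-methylbut-2-en-1-yl)-5-Lav-bicyclo[3.3.1]non-3-ene-2,9-dione
Conditions: second-generation Grubbs catalyst RuCl2(H2IMes)(PCy3)(=CHPh) (5 mol %), 2-methylbut-2-ene (solvent), 40 °C
Reagents that add atoms: 2-methylbut-2-ene, CC=C(C)C
Why: Olefin cross-metathesis of the monosubstituted alkene with excess 2-methylbut-2-ene gives the prenyl group, while the 1,1-disubstituted and trisubstituted alkenes of the lavandulyl group are inert or react degenerately.

Step 16
Reactants: 20 4-methoxy-8,8-dimethyl-7-endo-(3-methylbut-2-en-1-yl)-5-Lav-bicyclo[3.3.1]non-3-ene-2,9-dione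
Product: 21 4-methoxy-8,8-dimethyl-1,7-bis(3-methylbut-2-en-1-yl)-5-Lav-bicyclo[3.3.1]non-3-ene-2,9-dione (7-endo)
Conditions: LiN(i-Pr)2 (1.5 equiv), THF, −78 °C; 1-bromo-3-methylbut-2-ene, −78 → −40 °C
Reagents that add atoms: 1-bromo-3-methylbut-2-ene, CC(C)=CCBr
Why: Bridgehead lithiation–alkylation: C1–H lies between the C9 ketone and the C2 enone carbonyl and is removed by the amide base, and the configurationally fixed bridgehead carbanion is alkylated by the allylic bromide on its only open (exo) face.

Step 17
Reactants: 22 3-hydroxybenzoic acid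
Product: 23 tert-butyldimethylsilyl 3-(tert-butyldimethylsilyloxy)benzoate
Conditions: t-BuMe2SiCl (2.3 equiv), imidazole, DMF, rt
Reagents that add atoms: tert-butyldimethylsilyl chloride, CC(C)(C)[Si](C)(C)Cl
Why: Silylation of both the phenol and the acid gives an aryl silyl ether that tolerates lithium amides and a silyl ester that is the direct precursor of the acid chloride.

Step 18
Reactants: 23 tert-butyldimethylsilyl 3-(tert-butyldimethylsilyloxy)benzoate
Product: 24 3-(tert-butyldimethylsilyloxy)benzoyl chloride
Conditions: (COCl)2, DMF (cat.), CH2Cl2, 0 °C → rt; volatiles removed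
Reagents that add atoms: oxalyl chloride, O=C(Cl)C(Cl)=O
Why: Vilsmeier-type chlorination converts the silyl ester directly into the acid chloride under neutral conditions, so no HCl is formed that could cleave the aryl silyl ether.

Step 19
Reactants: 21 4-methoxy-8,8-dimethyl-1,7-bis(3-methylbut-2-en-1-yl)-5-Lav-bicyclo[3.3.1]non-3-ene-2,9-dione; 24 3-(tert-butyldimethylsilyloxy)benzoyl chloride
Product: 25 3-[3-(tert-butyldimethylsilyloxy)benzoyl]-4-methoxy-8,8-dimethyl-1,7-bis(3-methylbut-2-en-1-yl)-5-Lav-bicyclo[3.3.1]non-3-ene-2,9-dione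
Conditions: lithium 2,2,6,6-tetramethylpiperidide (3 equiv), THF, −78 °C; then 24, −78 → 0 °C
Reagents that add atoms: none
Why: Vinylic α-lithiation of the β-methoxy enone at C3, the only acidic C–H left, followed by acylation of the vinyllithium with the acid chloride installs the aroyl group, and the hindered product does not add a second equivalent.

Step 20
Reactants: 25 3-[3-(tert-butyldimethylsilyloxy)benzoyl]-4-methoxy-8,8-dimethyl-1,7-bis(3-methylbut-2-en-1-yl)-5-Lav-bicyclo[3.3.1]non-3-ene-2,9-dione
Product: 26 target, (1R,5R,7R)-4-hydroxy-3-(3-hydroxybenzoyl)-8,8-dimethyl-1,7-bis(3-methylbut-2-en-1-yl)-5-Lav-bicyclo[3.3.1]non-3-ene-2,9-dione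
Conditions: LiOH·H2O (10 equiv), dioxane–H2O 4:1, 90 °C; then 1 M HCl to pH 3
Reagents that add atoms: lithium hydroxide, [Li+].[OH-]
Why: Addition–elimination of hydroxide at C4 of the doubly acyl-activated vinylogous ester releases the enolised β-triketone and the same base cleaves the aryl silyl ether; no stereocentre can epimerise, since C1 and C5 are quaternary and neither C7–H nor the lavandulyl C–H is next to a carbonyl.

**Compound list**

1 | diethyl 2-(propan-2-ylidene)propanedioate | CCOC(=O)C(=C(C)C)C(=O)OCC | starting material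
2 | 2-(propan-2-ylidene)propane-1,3-diol | CC(C)=C(CO)CO | intermediate
3 | 2-(hydroxymethyl)-3-methylbut-2-enal | CC(C)=C(CO)C=O | intermediate
4 | 2-(dimethoxymethyl)-3-methylbut-2-en-1-ol | COC(OC)C(CO)=C(C)C | intermediate
5 | 1-bromo-2-(dimethoxymethyl)-3-methylbut-2-ene | COC(OC)C(CBr)=C(C)C | intermediate
6 | (R)-lavandulol, (2R)-5-methyl-2-(prop-1-en-2-yl)hex-4-en-1-ol | C=C(C)[C@@H](CC=C(C)C)CO | starting material
7 | (R)-lavandulyl iodide, (2R)-1-iodo-5-methyl-2-(prop-1-en-2-yl)hex-4-ene | C=C(C)[C@@H](CC=C(C)C)C[I] | intermediate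
8 | methyl acetoacetate | COC(=O)CC(C)=O | starting material
9 | methyl 2-Lav-3-oxobutanoate (epimers at C2) | C=C(C)[C@@H](CC=C(C)C)CC(C(C)=O)C(=O)OC | intermediate
10 | methyl 2-[2-(dimethoxymethyl)-3-methylbut-2-en-1-yl]-2-Lav-3-oxobutanoate (both epimers at C2) | C=C(C)[C@@H](CC=C(C)C)CC(CC(C(OC)OC)=C(C)C)(C(C)=O)C(=O)OC | intermediate
11 | methyl 2-[2-(dimethoxymethyl)-3-methylbut-2-en-1-yl]-2-Lav-3,5-dioxohexanoate (both epimers at C2) | C=C(C)[C@@H](CC=C(C)C)CC(CC(C(OC)OC)=C(C)C)(C(=O)CC(C)=O)C(=O)OC | intermediate
12 | 2-[2-(dimethoxymethyl)-3-methylbut-2-en-1-yl]-2-Lav-cyclohexane-1,3,5-trione | C=C(C)[C@@H](CC=C(C)C)CC1(CC(C(OC)OC)=C(C)C)C(=O)CC(=O)CC1=O | intermediate (not isolated)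
13 | 2-(2-formyl-3-methylbut-2-en-1-yl)-2-Lav-cyclohexane-1,3,5-trione | C=C(C)[C@@H](CC=C(C)C)CC1(CC(C=O)=C(C)C)C(=O)CC(=O)CC1=O | intermediate
14 | cage ketol, 10-hydroxy-8,8-dimethyl-5-Lav-adamantane-2,4,9-trione (plan numbering; OH expected away from the C8 methyls, configuration not needed) | C=C(C)[C@@H](CC=C(C)C)C[C@@]12C[C@@H]3C(C)(C)[C@@H](C(=O)[C@@H]([C@@H]3O)C1=O)C2=O | intermediate
15 | 7-endo-formyl-8,8-dimethyl-5-Lav-bicyclo[3.3.1]nonane-2,4,9-trione (formed as its lithium enolate) | C=C(C)[C@@H](CC=C(C)C)C[C@@]12C[C@@H](C=O)C(C)(C)[C@@H](C(=O)CC1=O)C2=O | intermediate (not isolated)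
16 | 7-endo-(1-hydroxyprop-2-en-1-yl)-8,8-dimethyl-5-Lav-bicyclo[3.3.1]nonane-2,4,9-trione (both carbinol epimers) | C=C(C)[C@@H](CC=C(C)C)C[C@@]12C[C@@H](C(O)C=C)C(C)(C)[C@@H](C(=O)CC1=O)C2=O | intermediate
17 | 7-endo-(1-hydroxyprop-2-en-1-yl)-4-methoxy-8,8-dimethyl-5-Lav-bicyclo[3.3.1]non-3-ene-2,9-dione | C=C(C)[C@@H](CC=C(C)C)C[C@@]12C[C@@H](C(O)C=C)C(C)(C)[C@@H](C(=O)C=C1OC)C2=O | intermediate
18 | 7-endo-(1-acetoxyprop-2-en-1-yl)-4-methoxy-8,8-dimethyl-5-Lav-bicyclo[3.3.1]non-3-ene-2,9-dione | C=C(C)[C@@H](CC=C(C)C)C[C@@]12C[C@@H](C(OC(C)=O)C=C)C(C)(C)[C@@H](C(=O)C=C1OC)C2=O | intermediate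
19 | 7-endo-allyl-4-methoxy-8,8-dimethyl-5-Lav-bicyclo[3.3.1]non-3-ene-2,9-dione | C=C(C)[C@@H](CC=C(C)C)C[C@@]12C[C@@H](CC=C)C(C)(C)[C@@H](C(=O)C=C1OC)C2=O | intermediate
20 | 4-methoxy-8,8-dimethyl-7-endo-(3-methylbut-2-en-1-yl)-5-Lav-bicyclo[3.3.1]non-3-ene-2,9-dione | C=C(C)[C@@H](CC=C(C)C)C[C@@]12C[C@@H](CC=C(C)C)C(C)(C)[C@@H](C(=O)C=C1OC)C2=O | intermediate
21 | 4-methoxy-8,8-dimethyl-1,7-bis(3-methylbut-2-en-1-yl)-5-Lav-bicyclo[3.3.1]non-3-ene-2,9-dione (7-endo) | C=C(C)[C@@H](CC=C(C)C)C[C@@]12C[C@@H](CC=C(C)C)C(C)(C)[C@@](CC=C(C)C)(C(=O)C=C1OC)C2=O | intermediate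
22 | 3-hydroxybenzoic acid | O=C(O)c1cccc(O)c1 | starting material
23 | tert-butyldimethylsilyl 3-(tert-butyldimethylsilyloxy)benzoate | CC(C)(C)[Si](C)(C)OC(=O)c1cccc(O[Si](C)(C)C(C)(C)C)c1 | intermediate
24 | 3-(tert-butyldimethylsilyloxy)benzoyl chloride | CC(C)(C)[Si](C)(C)Oc1cccc(C(Cl)=O)c1 | intermediate
25 | 3-[3-(tert-butyldimethylsilyloxy)benzoyl]-4-methoxy-8,8-dimethyl-1,7-bis(3-methylbut-2-en-1-yl)-5-Lav-bicyclo[3.3.1]non-3-ene-2,9-dione | C=C(C)[C@@H](CC=C(C)C)C[C@@]12C[C@@H](CC=C(C)C)C(C)(C)[C@@](CC=C(C)C)(C(=O)C(C(=O)c3cccc(O[Si](C)(C)C(C)(C)C)c3)=C1OC)C2=O | intermediate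
26 | (1R,5R,7R)-4-hydroxy-3-(3-hydroxybenzoyl)-8,8-dimethyl-1,7-bis(3-methylbut-2-en-1-yl)-5-[(2S)-5-methyl-2-(prop-1-en-2-yl)hex-4-en-1-yl]bicyclo[3.3.1]non-3-ene-2,9-dione (7-endo prenyl) | C=C(C)[C@@H](CC=C(C)C)C[C@@]12C[C@@H](CC=C(C)C)C(C)(C)[C@@](CC=C(C)C)(C(=O)C(C(=O)c3cccc(O)c3)=C1O)C2=O | target

**Step count and risks**

Total steps: 20. Longest linear sequence: 16 steps (steps 1–4, 7–16, 19, 20). The iodide (step 5), the first alkylation (step 6) and the acid chloride (steps 17, 18) are side branches.

Steps most likely to fail: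

1. Step 10 (proposed new method). The ion pair may discriminate poorly between the two enol termini, so that both cage diastereomers form. Fallback with known chemistry: give up catalyst control and use the lavandulyl centre as an internal resolving element. Starting from 13, the cascade is run with achiral tetrabutylammonium bromide and CsOH·H2O, the known non-asymmetric form of this Michael–aldol annulation. This should give 14 together with the mirror-cage diastereomer F1 in comparable amounts. The two are diastereomers and are separated by preparative chromatography; 14 re-enters the route at step 11.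

2. Step 16. Deprotonation at the bridgehead next to the gem-dimethyl carbon may fail, or the hindered carbanion may not be alkylated (competing C3 lithiation, recovered material). Fallback: starting from 20, the bridgehead anion is quenched with the small electrophile iodine (LiN(i-Pr)2, THF, −78 °C; I2) to give the bridgehead iodide F2. A radical Keck allylation (allyltributylstannane, AIBN, benzene, 80 °C) then forms the C1–C bond through the bridgehead radical and gives the 1-allyl compound F3. Cross-metathesis with 2-methylbut-2-ene under the conditions of step 15 returns to the route at 21.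

3. Step 9. The diketone dianion may close through oxygen to a pyran-2,4-dione, or fail to reach the hindered ester. Fallback: the ring is built by a 3+3 double Claisen with a doubly activated nucleophile. Starting from 7 and 5, dimethyl malonate is alkylated with 7 (NaH, THF–DMF) to dimethyl 2-Lav-malonate F4 and then with 5 (NaH, THF) to the dialkylmalonate F5. F5 is condensed with the dianion of 8 (NaH, then n-BuLi, THF, 0 °C → rt): intermolecular Claisen at the γ-carbon, then Dieckmann closure through the β-keto ester methylene, giving the trione ester F6. Saponification (2 M NaOH, MeOH–H2O, 60 °C) gives the trione acid F7, which loses CO2 on acidification to give 12; this is hydrolysed as in step 9 and the route is rejoined at 13.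

**Further compounds**

F1 | step 10 | mirror-cage diastereomer of 14 (all cage centres inverted, same lavandulyl centre) | C=C(C)[C@@H](CC=C(C)C)C[C@]12C[C@H]3C(C)(C)[C@H](C(=O)[C@H]([C@H]3O)C1=O)C2=O
F2 | step 16 | 1-iodo-4-methoxy-8,8-dimethyl-7-endo-(3-methylbut-2-en-1-yl)-5-Lav-bicyclo[3.3.1]non-3-ene-2,9-dione | C=C(C)[C@@H](CC=C(C)C)C[C@@]12C[C@@H](CC=C(C)C)C(C)(C)[C@@]([I])(C(=O)C=C1OC)C2=O
F3 | step 16 | 1-allyl-4-methoxy-8,8-dimethyl-7-endo-(3-methylbut-2-en-1-yl)-5-Lav-bicyclo[3.3.1]non-3-ene-2,9-dione | C=C(C)[C@@H](CC=C(C)C)C[C@@]12C[C@@H](CC=C(C)C)C(C)(C)[C@@](CC=C)(C(=O)C=C1OC)C2=O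
F4 | step 9 | dimethyl 2-Lav-propanedioate | C=C(C)[C@@H](CC=C(C)C)CC(C(=O)OC)C(=O)OC
F5 | step 9 | dimethyl 2-[2-(dimethoxymethyl)-3-methylbut-2-en-1-yl]-2-Lav-propanedioate | C=C(C)[C@@H](CC=C(C)C)CC(CC(C(OC)OC)=C(C)C)(C(=O)OC)C(=O)OC
F6 | step 9 | methyl 3-[2-(dimethoxymethyl)-3-methylbut-2-en-1-yl]-3-Lav-2,4,6-trioxocyclohexane-1-carboxylate (isomer and enol mixture) | C=C(C)[C@@H](CC=C(C)C)CC1(CC(C(OC)OC)=C(C)C)C(=O)CC(=O)C(C(=O)OC)C1=O
F7 | step 9 | 3-[2-(dimethoxymethyl)-3-methylbut-2-en-1-yl]-3-Lav-2,4,6-trioxocyclohexane-1-carboxylic acid | C=C(C)[C@@H](CC=C(C)C)CC1(CC(C(OC)OC)=C(C)C)C(=O)CC(=O)C(C(=O)O)C1=O
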